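The route cuts the C12–C13 bond of the hexadecanoyl chain. C13 bears two almost indistinguishable arms, propyl (C14–C16) and the C1–C12 chain, so its configuration is set while C13 carries boron instead of oxygen. A nickel/chiral diamine catalyst couples a racemic 1-chlorobutyl pinacol boronate with a C12 alkylzinc bromide ending in an ethyl ester, making the C12–C13 bond and the C13 stereocenter in one stereoconvergent operation. Oxidation of C–B with retention then gives the carbinol. The only ring, the phloroglucinol ring, is attached last at C1 by acylating a lithiated tris-MOM ether with a Weinreb amide, followed by one acidic deprotection.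

Key step: step 4

Numbering: chain carbons run from the aryl ketone carbon (C1) to the terminal methyl (C16); C13 is the stereocenter.

Assumption: the (S,S)-enantiomer of the diamine is written as the one that gives the (13S)-boronate; if the first run (oxidation to the alcohol, MTPA ester analysis) shows the opposite sense, the (R,R)-enantiomer is used with no other change.

Step 1
Reactants: 1 propylboronic acid pinacol ester (4,4,5,5-tetramethyl-2-propyl-1,3,2-dioxaborolane); 2 dichloromethane
Product: 5 rac-2-(1-chlorobutyl)-4,4,5,5-tetramethyl-1,3,2-dioxaborolane, via (dichloromethyl)lithium 3 (not isolated), via lithium boronate complex 4 (not isolated)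
Conditions: CH2Cl2, n-BuLi, THF, −100 °C; then 1; ZnCl2, −100 °C → rt
Reagents that add atoms: none
Why: Matteson homologation: (dichloromethyl)lithium, made by deprotonating dichloromethane at −100 °C, adds to boron and the propyl group of the resulting ate complex migrates from boron to carbon with loss of chloride (ZnCl2-assisted), giving the α-chloroboronate as a racemate, which is all the stereoconvergent step 4 requires.

Step 2
Reactants: 6 12-bromododecanoic acid
Product: 7 ethyl 12-bromododecanoate
Conditions: EtOH, H2SO4 (cat.), reflux
Reagents that add atoms: ethanol, CCO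
Why: Fischer esterification of an unhindered carboxylic acid in excess ethanol; the primary bromide does not react under these acidic conditions.

Step 3
Reactants: 7 ethyl 12-bromododecanoate
Product: 8 (12-ethoxy-12-oxododecyl)zinc bromide (titrated DMA solution, decanted from excess zinc)
Conditions: Zn dust, I2 (5 mol%), DMA, 70–80 °C
Reagents that add atoms: zinc, [Zn]
Why: Direct oxidative insertion of iodine-activated zinc into the primary C–Br bond in a polar amide solvent gives the alkylzinc bromide, a nucleophile too mild to attack its own ethyl ester, which is kept as the spectator group because it also tolerates the nickel catalyst and perborate and can be turned into the acylating group only after the C–B bond has been oxidised.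

Step 4
Reactants: 5 rac-2-(1-chlorobutyl)-4,4,5,5-tetramethyl-1,3,2-dioxaborolane; 8 (12-ethoxy-12-oxododecyl)zinc bromide (1.8 equiv)
Product: 9 ethyl (13S)-13-(4,4,5,5-tetramethyl-1,3,2-dioxaborolan-2-yl)hexadecanoate
Conditions: NiBr2·diglyme (10 mol%), (S,S)-N,N′-dimethyl-1,2-diphenylethane-1,2-diamine (13 mol%), THF/DMA, 0 °C
Reagents that add atoms: none
Why: Transmetallation of 8 to the diamine-ligated divalent nickel bromide gives a chiral alkylnickel complex, while a monovalent nickel species abstracts chlorine from either enantiomer of 5 to give one planar α-boryl radical at C13, stabilised by the empty p orbital on boron. The radical is captured by the chiral divalent alkylnickel complex and the resulting trivalent nickel species reductively eliminates, forming the C12–C13 bond and returning monovalent nickel to the cycle. The closest known reaction type is the nickel-catalysed enantioconvergent Negishi alkyl–alkyl coupling of racemic α-haloboronates with alkylzinc halides; no ring is closed. The new C13 stereocenter is set by catalyst control: the chiral diamine on nickel selects one face of the radical through the size contrast between the pinacol boronate and the slim propyl group, whatever the configuration of the chloride consumed. The step needs enantioselectivity and chemoselectivity for cross-coupling over β-hydride elimination; these should be secured by the steric difference at C13, by the radical-stabilising boron, and by the inertness of the remote ethyl ester towards the alkylzinc bromide and nickel.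

Step 5
Reactants: 9 ethyl (13S)-13-(4,4,5,5-tetramethyl-1,3,2-dioxaborolan-2-yl)hexadecanoate
Product: 11 ethyl (13S)-13-hydroxyhexadecanoate, via borate ester 10 (not isolated)
Conditions: NaBO3·4H2O, THF/H2O, rt
Reagents that add atoms: sodium perborate tetrahydrate, [Na+].[O-]OB=O.O.O.O.O
Why: Oxidation of the C–B bond: perborate-derived peroxide adds to boron and the C13 alkyl group shifts from boron to oxygen with retention of configuration, the borate ester hydrolysing in situ; the mild reagent spares the ethyl ester and the descriptor remains S because oxygen takes the place of boron without changing the sense of the ranked substituents.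

Step 6
Reactants: 11 ethyl (13S)-13-hydroxyhexadecanoate
Product: 12 ethyl (13S)-13-[(tert-butyldimethylsilyl)oxy]hexadecanoate
Conditions: TBSCl, imidazole, DMF, rt
Reagents that add atoms: tert-butyldimethylsilyl chloride, CC(C)(C)[Si](C)(C)Cl
Why: Standard silylation of a secondary alcohol with an imidazole-activated silyl chloride; the ether masks the hydroxyl against the Grignard and aryllithium reagents of steps 7 and 9, and no bond to C13 is broken.

Step 7
Reactants: 12 ethyl (13S)-13-[(tert-butyldimethylsilyl)oxy]hexadecanoate
Product: 13 (13S)-13-[(tert-butyldimethylsilyl)oxy]-N-methoxy-N-methylhexadecanamide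
Conditions: MeNH(OMe)·HCl, iPrMgCl, THF, −20 → 0 °C
Reagents that add atoms: N,O-dimethylhydroxylamine hydrochloride, CNOC.Cl
Why: Direct conversion of an ester into a Weinreb amide: the chloromagnesium amide formed from the amine salt and iPrMgCl adds to the ester faster than iPrMgCl does at low temperature, and the resulting N-methoxy-N-methylamide is stable to the excess reagent; the silyl ether is inert.

Step 8
Reactants: 14 phloroglucinol (benzene-1,3,5-triol, anhydrous)
Product: 15 1,3,5-tris(methoxymethoxy)benzene
Conditions: MOMCl, iPr2NEt, CH2Cl2, 0 °C → rt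
Reagents that add atoms: chloromethyl methyl ether, COCCl
Why: Williamson-type O-alkylation of the three phenols with the hard alkoxymethyl electrophile under an amine base, which favours ether formation over C-alkylation of the phloroglucinol ring.

Step 9
Reactants: 15 1,3,5-tris(methoxymethoxy)benzene (1.5 equiv); 13 (13S)-13-[(tert-butyldimethylsilyl)oxy]-N-methoxy-N-methylhexadecanamide
Product: 18 (13S)-13-[(tert-butyldimethylsilyl)oxy]-1-[2,4,6-tris(methoxymethoxy)phenyl]hexadecan-1-one, via [2,4,6-tris(methoxymethoxy)phenyl]lithium 16 (not isolated), via tetrahedral lithium adduct 17 (not isolated)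
Conditions: n-BuLi, THF, 0 °C; then 13, −78 → 0 °C; H2O
Reagents that add atoms: none
Why: Directed ortho-metalation between two MOM ethers gives the aryllithium, which adds once to the Weinreb amide because the five-membered lithium chelate of the tetrahedral adduct survives until the aqueous quench (Weinreb ketone synthesis); the silyl ether and the remote C13 stereocenter are untouched.

Step 10
Reactants: 18 (13S)-13-[(tert-butyldimethylsilyl)oxy]-1-[2,4,6-tris(methoxymethoxy)phenyl]hexadecan-1-one
Product: 19 (13S)-13-hydroxy-1-(2,4,6-trihydroxyphenyl)hexadecan-1-one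
Conditions: HCl, MeOH, 40 °C
Reagents that add atoms: none
Why: Acid-catalysed acetal exchange with methanol removes the three MOM groups and acid methanolysis cleaves the secondary silyl ether in the same pot; C13 is an unactivated secondary carbinol that does not ionise under these conditions, so its configuration is preserved.

Compound list
1 | propylboronic acid pinacol ester (4,4,5,5-tetramethyl-2-propyl-1,3,2-dioxaborolane) | CCCB1OC(C)(C)C(C)(C)O1 | starting material
2 | dichloromethane | ClCCl | starting material
3 | (dichloromethyl)lithium | [Li]C(Cl)Cl | intermediate (not isolated)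
4 | lithium 2-(dichloromethyl)-4,4,5,5-tetramethyl-2-propyl-1,3,2-dioxaborolan-2-uide (boronate ate complex) | CCC[B-]1(C(Cl)Cl)OC(C)(C)C(C)(C)O1.[Li+] | intermediate (not isolated)
5 | rac-2-(1-chlorobutyl)-4,4,5,5-tetramethyl-1,3,2-dioxaborolane | CCCC(Cl)B1OC(C)(C)C(C)(C)O1 | intermediate
6 | 12-bromododecanoic acid | OC(=O)CCCCCCCCCCCBr | starting material
7 | ethyl 12-bromododecanoate | CCOC(=O)CCCCCCCCCCCBr | intermediate
8 | (12-ethoxy-12-oxododecyl)zinc bromide | CCOC(=O)CCCCCCCCCCC[Zn]Br | intermediate
9 | ethyl (13S)-13-(4,4,5,5-tetramethyl-1,3,2-dioxaborolan-2-yl)hexadecanoate | CCC[C@H](B1OC(C)(C)C(C)(C)O1)CCCCCCCCCCCC(=O)OCC | intermediate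
10 | ethyl (13S)-13-[(4,4,5,5-tetramethyl-1,3,2-dioxaborolan-2-yl)oxy]hexadecanoate (borate ester) | CCC[C@H](OB1OC(C)(C)C(C)(C)O1)CCCCCCCCCCCC(=O)OCC | intermediate (not isolated)
11 | ethyl (13S)-13-hydroxyhexadecanoate | CCC[C@H](O)CCCCCCCCCCCC(=O)OCC | intermediate
12 | ethyl (13S)-13-[(tert-butyldimethylsilyl)oxy]hexadecanoate | CCC[C@H](O[Si](C)(C)C(C)(C)C)CCCCCCCCCCCC(=O)OCC | intermediate
13 | (13S)-13-[(tert-butyldimethylsilyl)oxy]-N-methoxy-N-methylhexadecanamide | CCC[C@H](O[Si](C)(C)C(C)(C)C)CCCCCCCCCCCC(=O)N(C)OC | intermediate
14 | phloroglucinol (benzene-1,3,5-triol) | Oc1cc(O)cc(O)c1 | starting material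
15 | 1,3,5-tris(methoxymethoxy)benzene | COCOc1cc(OCOC)cc(OCOC)c1 | intermediate
16 | [2,4,6-tris(methoxymethoxy)phenyl]lithium | [Li]c1c(OCOC)cc(OCOC)cc1OCOC | intermediate (not isolated)
17 | lithium (13S)-13-[(tert-butyldimethylsilyl)oxy]-1-[methoxy(methyl)amino]-1-[2,4,6-tris(methoxymethoxy)phenyl]hexadecan-1-olate (tetrahedral adduct, C1 unassigned) | CCC[C@H](O[Si](C)(C)C(C)(C)C)CCCCCCCCCCCC(O[Li])(N(C)OC)c1c(OCOC)cc(OCOC)cc1OCOC | intermediate (not isolated)
18 | (13S)-13-[(tert-butyldimethylsilyl)oxy]-1-[2,4,6-tris(methoxymethoxy)phenyl]hexadecan-1-one | CCC[C@H](O[Si](C)(C)C(C)(C)C)CCCCCCCCCCCC(=O)c1c(OCOC)cc(OCOC)cc1OCOC | intermediate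
19 | (13S)-13-hydroxy-1-(2,4,6-trihydroxyphenyl)hexadecan-1-one | CCC[C@H](O)CCCCCCCCCCCC(=O)c1c(O)cc(O)cc1O | target

Total step count: 10.
Longest linear sequence: 8 steps (steps 2, 3, 4, 5, 6, 7, 9, 10, from 12-bromododecanoic acid).

Steps most likely to fail

Step 4. The chiral nickel complex may discriminate the two faces of the α-boryl radical poorly, or the alkylnickel intermediate may be lost by β-hydride elimination and protodemetallation so that conversion stalls. The fallback sets out from zinc reagent 8 and comes back at hydroxy ester 11. Reagent 8 is acylated with but-2-ynoyl chloride under Pd(PPh3)4 catalysis (zerovalent palladium) in THF to give ethyl 13-oxohexadec-14-ynoate F1. In F1 the C14–C16 arm is temporarily an alkyne and therefore clearly different from the C1–C12 chain. Noyori transfer hydrogenation with RuCl[(R,R)-TsDPEN](p-cymene) in iPrOH should then give ethyl (13R)-13-hydroxyhexadec-14-ynoate F2; the descriptor is R only because the alkynyl arm outranks the chain, and the spatial arrangement is that of the target. Hydrogenation over Pd/C in EtOAc saturates the triple bond and delivers 11, whose descriptor becomes S without any change at C13.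

Step 9. Ortho-lithiation may be incomplete, the doubly ortho-substituted aryllithium may attack the amide slowly, or it may deprotonate the amide at C2, so that 13 is returned. The fallback sets out from ester 12 and comes back at ketone 18. DIBAL-H in CH2Cl2 at −78 °C reduces 12 to (13S)-13-[(tert-butyldimethylsilyl)oxy]hexadecanal F3. Aryllithium 16 adds to this more electrophilic aldehyde to give (13S)-13-[(tert-butyldimethylsilyl)oxy]-1-[2,4,6-tris(methoxymethoxy)phenyl]hexadecan-1-ol F4 as a mixture of C1 epimers. Dess–Martin periodinane (NaHCO3, CH2Cl2) oxidises both epimers to 18.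

Step 10. Formaldehyde equivalents released from the MOM ethers may alkylate the electron-rich ring and form methylene-bridged by-products, or the chelated ortho MOM groups may come off incompletely under conditions mild enough to spare the acyl group. The fallback uses benzyl ethers removed by hydrogenolysis; it sets out from phloroglucinol 14 and Weinreb amide 13 and comes back at target 19. Compound 14 is O-benzylated (BnBr, K2CO3, DMF) to 1,3,5-tris(benzyloxy)benzene F5 and monobrominated with NBS (CH2Cl2, −78 °C) to 2-bromo-1,3,5-tris(benzyloxy)benzene F6. Bromine–lithium exchange with n-BuLi (THF, −78 °C) gives [2,4,6-tris(benzyloxy)phenyl]lithium F7. F7 adds to 13 through the tetrahedral lithium adduct F8 to give, after aqueous quench, (13S)-13-[(tert-butyldimethylsilyl)oxy]-1-[2,4,6-tris(benzyloxy)phenyl]hexadecan-1-one F9. Hydrogenolysis (H2, Pd/C, EtOAc) gives (13S)-13-[(tert-butyldimethylsilyl)oxy]-1-(2,4,6-trihydroxyphenyl)hexadecan-1-one F10, and HCl in MeOH cleaves the silyl ether to give 19 with no formaldehyde source present.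

Further compounds
F1 | step 4 | ethyl 13-oxohexadec-14-ynoate | CC#CC(=O)CCCCCCCCCCCC(=O)OCC
F2 | step 4 | ethyl (13R)-13-hydroxyhexadec-14-ynoate | CC#C[C@H](O)CCCCCCCCCCCC(=O)OCC
F3 | step 9 | (13S)-13-[(tert-butyldimethylsilyl)oxy]hexadecanal | CCC[C@H](O[Si](C)(C)C(C)(C)C)CCCCCCCCCCCC=O
F4 | step 9 | (13S)-13-[(tert-butyldimethylsilyl)oxy]-1-[2,4,6-tris(methoxymethoxy)phenyl]hexadecan-1-ol (C1 epimers) | CCC[C@H](O[Si](C)(C)C(C)(C)C)CCCCCCCCCCCC(O)c1c(OCOC)cc(OCOC)cc1OCOC
F5 | step 10 | 1,3,5-tris(benzyloxy)benzene | c1ccccc1COc1cc(OCc2ccccc2)cc(OCc2ccccc2)c1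
F6 | step 10 | 2-bromo-1,3,5-tris(benzyloxy)benzene | Brc1c(OCc2ccccc2)cc(OCc2ccccc2)cc1OCc1ccccc1
F7 | step 10 | [2,4,6-tris(benzyloxy)phenyl]lithium | [Li]c1c(OCc2ccccc2)cc(OCc2ccccc2)cc1OCc1ccccc1
F8 | step 10 | lithium (13S)-13-[(tert-butyldimethylsilyl)oxy]-1-[methoxy(methyl)amino]-1-[2,4,6-tris(benzyloxy)phenyl]hexadecan-1-olate (tetrahedral adduct, C1 unassigned) | CCC[C@H](O[Si](C)(C)C(C)(C)C)CCCCCCCCCCCC(O[Li])(N(C)OC)c1c(OCc2ccccc2)cc(OCc2ccccc2)cc1OCc1ccccc1
F9 | step 10 | (13S)-13-[(tert-butyldimethylsilyl)oxy]-1-[2,4,6-tris(benzyloxy)phenyl]hexadecan-1-one | CCC[C@H](O[Si](C)(C)C(C)(C)C)CCCCCCCCCCCC(=O)c1c(OCc2ccccc2)cc(OCc2ccccc2)cc1OCc1ccccc1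
F10 | step 10 | (13S)-13-[(tert-butyldimethylsilyl)oxy]-1-(2,4,6-trihydroxyphenyl)hexadecan-1-one | CCC[C@H](O[Si](C)(C)C(C)(C)C)CCCCCCCCCCCC(=O)c1c(O)cc(O)cc1O
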